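**Retrosynthetic overview**

1. 36 ⇐ 33: the γ-lactone ring (O–C2–C1–C15–C16) is made by contracting a six-membered 3-diazo-oxane-2,4-dione (O–C2–C1–C17′(=O)–C15(=N2)–C16). A photochemical Wolff 1,2-shift moves C1 from C17′ to C15 (forming C1–C15 with retention), N2 is extruded, and C17′ then leaves as CO2 in a decarboxylative Mannich methylenation.
2. Enabling feature: the C1–C15 bond lies only in the five-membered lactone and joins the stereogenic ring CH (C1, next to the O-bearing C2) to an α-carbon that carries one exocyclic carbon. C1 can therefore sit on a ketone carbon of a cis-5,6-disubstituted oxanedione and be shifted stereospecifically.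
3. 33 ⇐ diazo transfer ⇐ 32 ⇐ ring-closing metathesis at C6=C7 of seco-diene 31, so the 14-membered ring is closed onto the preformed six-membered ring.
4. 31 ⇐ acylketene lactonisation and Masamune–Brooks homologation ⇐ Evans syn aldol (C1–C2 bond, sets C1 and C2) of imide 19 with dienal 23.
5. 19 ⇐ (S)-linalool (C8), Still–Gennari olefination and Sharpless epoxidation (C11, C12), allylboration (C13). Ring order: oxirane, oxanedione, 14-membered carbocycle, γ-lactone by contraction.

Key step: step 21

Numbering: cembrane numbering throughout. C1 = ring carbon bearing C15; C2 = lactone O–CH; C3=C4(C18); C6=C7; C8(C19)–OH; C11–C12(C20) oxirane; C13–OAc; C14; C15 = lactone α-carbon; C16 = lactone C=O; C17 = exocyclic CH2. C17′ = ketone carbon of the temporary oxanedione.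

Assumption: (S)-(+)-linalool is used as purchased in high enantiomeric purity; its carbinol carbon becomes C8.

**Route**

Step 1
Reactants: 1 (S)-(+)-linalool
Product: 2 (3S)-3,7-dimethyl-3-(triethylsilyloxy)octa-1,6-diene
Conditions: Et3SiOTf, 2,6-lutidine, CH2Cl2, −78 → 0 °C
Reagents that add atoms: triethylsilyl trifluoromethanesulfonate, CC[Si](CC)(CC)OS(=O)(=O)C(F)(F)F
Why: Silyl triflate silylation of a hindered tertiary allylic alcohol is routine and masks the C8 hydroxyl (stereocentre taken from the chiral pool) so that neither a lactol nor an oxa-Michael adduct can form in steps 2 and 3.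

Step 2
Reactants: 2 silyl ether
Product: 4 (4S)-4-methyl-4-(triethylsilyloxy)hex-5-enal, via ozonide 3 (not isolated)
Conditions: O3, CH2Cl2, −78 °C (Sudan red end point); then Me2S, −78 °C → rt
Reagents that add atoms: ozone, [O-][O+]=O
Why: In this ozonolysis the electron-rich trisubstituted alkene should react far faster than the vinyl group next to the quaternary silyloxy carbon, so indicator-controlled addition should cleave only the isopropylidene unit.

Step 3
Reactants: 4 aldehyde; 5 methyl 2-[bis(2,2,2-trifluoroethoxy)phosphoryl]propanoate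
Product: 6 methyl (2Z,6S)-2,6-dimethyl-6-(triethylsilyloxy)octa-2,7-dienoate
Conditions: KN(SiMe3)2, 18-crown-6, THF, −78 °C
Reagents that add atoms: none
Why: Still–Gennari olefination under dissociating conditions eliminates kinetically to the Z-enoate, fixing the C11=C12 geometry that later becomes the cis-oxirane.

Step 4
Reactants: 6 Z-enoate
Product: 7 (2Z,6S)-2,6-dimethyl-6-(triethylsilyloxy)octa-2,7-dien-1-ol
Conditions: i-Bu2AlH, CH2Cl2, −78 °C
Reagents that add atoms: none
Why: 1,2-Reduction of the enoate by i-Bu2AlH gives the allylic alcohol without touching the alkene geometry or the silyl ether.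

Step 5
Reactants: 7 Z-allylic alcohol
Product: 8 [(2R,3S)-2-methyl-3-[(3S)-3-methyl-3-(triethylsilyloxy)pent-4-enyl]oxiran-2-yl]methanol
Conditions: Ti(OiPr)4, D-(−)-diisopropyl tartrate, t-BuOOH, 4 Å molecular sieves, CH2Cl2, −20 °C
Reagents that add atoms: tert-butyl hydroperoxide, CC(C)(C)OO
Why: Sharpless asymmetric epoxidation delivers oxygen to one face of the Z-2-methyl allylic alcohol under reagent control (D-(−)-tartrate should give the (2R,3S)-epoxy alcohol, which is the 11S,12S oxirane of the target), the syn transfer keeps C10 and C13 cis, and the vinyl silyl ether is not an allylic alcohol and should stay untouched.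

Step 6
Reactants: 8 epoxy alcohol
Product: 9 (2S,3S)-2-methyl-3-[(3S)-3-methyl-3-(triethylsilyloxy)pent-4-enyl]oxirane-2-carbaldehyde
Conditions: Dess–Martin periodinane, pyridine, CH2Cl2, 0 °C → rt
Reagents that add atoms: none
Why: Buffered Dess–Martin oxidation gives an aldehyde whose α-carbon (C12) is quaternary, so no epimerisation is possible.

Step 7
Reactants: 9 epoxy aldehyde
Product: 11 (1R)-1-[(2R,3S)-2-methyl-3-[(3S)-3-methyl-3-(triethylsilyloxy)pent-4-enyl]oxiran-2-yl]but-3-en-1-ol, via borinate 10 (not isolated)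
Conditions: (+)-Ipc2BOMe, CH2=CHCH2MgBr, Et2O, 0 °C → rt; then 9, −78 °C; then NaBO3·4H2O, THF/H2O, rt
Reagents that add atoms: (+)-B-allyldiisopinocampheylborane, C=CCB([C@H]1C[C@H]2C[C@@H]([C@@H]1C)C2(C)C)[C@H]1C[C@H]2C[C@@H]([C@@H]1C)C2(C)C, made in the flask from (+)-B-methoxydiisopinocampheylborane, COB([C@H]1C[C@H]2C[C@@H]([C@@H]1C)C2(C)C)[C@H]1C[C@H]2C[C@@H]([C@@H]1C)C2(C)C, and allylmagnesium bromide, C=CC[Mg]Br
Why: Brown allylboration through a closed chair transition state should send the allyl group to the Re face of the aldehyde under reagent control, setting 13R under non-acidic conditions that spare the epoxide.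

Step 8
Reactants: 11 homoallylic alcohol
Product: 12 (1R)-1-[(2S,3S)-2-methyl-3-[(3S)-3-methyl-3-(triethylsilyloxy)pent-4-enyl]oxiran-2-yl]but-3-enyl acetate
Conditions: Ac2O, Et3N, DMAP (cat), CH2Cl2, 0 °C → rt
Reagents that add atoms: acetic anhydride, CC(=O)OC(C)=O
Why: DMAP-catalysed acylation installs the C13 acetate of the target directly and blocks Payne rearrangement in later steps.

Step 9
Reactants: 12 homoallylic acetate
Product: 14 (1R)-4-hydroxy-1-[(2S,3S)-2-methyl-3-[(3S)-3-methyl-3-(triethylsilyloxy)pent-4-enyl]oxiran-2-yl]butyl acetate, via B-alkyl-9-BBN adduct 13 (not isolated)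
Conditions: 9-BBN-H (1.05 equiv), THF, 0 °C → rt; then H2O2, aq NaOAc, 0 °C
Reagents that add atoms: hydrogen peroxide, OO
Why: In this hydroboration–oxidation the sterically demanding borane should add anti-Markovnikov to the unhindered allyl terminus in preference to the vinyl group flanked by the quaternary silyloxy carbon, and buffered peroxide spares the acetate.

Step 10
Reactants: 14 primary alcohol
Product: 16 (4R)-4-acetoxy-4-[(2S,3S)-2-methyl-3-[(3S)-3-methyl-3-(triethylsilyloxy)pent-4-enyl]oxiran-2-yl]butanoic acid, via aldehyde 15 (not isolated)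
Conditions: TEMPO (cat), PhI(OAc)2, MeCN/pH 7 buffer, rt
Reagents that add atoms: water, O
Why: Oxoammonium oxidation in wet acetonitrile takes the primary alcohol through the aldehyde hydrate to the acid without touching alkenes, oxirane or silyl ether, and the epoxy acid is carried on at once as its triethylammonium salt.

Step 11
Reactants: 16 acid; 17 (R)-4-benzyl-1,3-oxazolidin-2-one
Product: 19 (1R)-4-[(4R)-4-benzyl-2-oxo-1,3-oxazolidin-3-yl]-4-oxo-1-[(2S,3S)-2-methyl-3-[(3S)-3-methyl-3-(triethylsilyloxy)pent-4-enyl]oxiran-2-yl]butyl acetate, via mixed pivalic anhydride 18 (not isolated)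
Conditions: t-BuCOCl, Et3N, THF, −20 °C; then 17, LiCl, −20 °C → rt
Reagents that add atoms: none
Why: Mixed-anhydride N-acylation of the oxazolidinone under LiCl/Et3N needs no strong base and should occur at the less hindered carbonyl of the anhydride.

Step 12
Reactants: 20 pent-1-en-4-yne
Product: 22 (2E)-3-methylhexa-2,5-dien-1-ol, via alkenylalane 21 (not isolated)
Conditions: AlMe3, Cp2ZrCl2 (cat), CH2Cl2, 0 °C → rt; then n-BuLi, (CH2O)n, THF, −30 °C → rt
Reagents that add atoms: trimethylaluminium, C[Al](C)C; formaldehyde (as paraformaldehyde), C=O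
Why: Zirconium-catalysed carboalumination adds methyl and aluminium syn across the terminal alkyne (methyl to the internal carbon, isolated alkene inert), and hydroxymethylation of the alanate with retention fixes the 3E geometry.

Step 13
Reactants: 22 dienol
Product: 23 (2E)-3-methylhexa-2,5-dienal
Conditions: MnO2, CH2Cl2, rt
Reagents that add atoms: none
Why: Manganese dioxide oxidises the allylic alcohol selectively under neutral conditions that should not conjugate the skipped diene.

Step 14
Reactants: 19 imide; 23 dienal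
Product: 25 syn-aldol adduct (imide carbonyl on C1, free 2-OH, C3=C4 E, terminal C6 alkene), via boron enolate 24 (not isolated)
Conditions: i-Pr2NEt, then Bu2BOTf, CH2Cl2, −78 → 0 °C; 23, −78 → 0 °C; then pH 7 buffer, MeOH, H2O2, 0 °C
Reagents that add atoms: none
Why: In this Evans syn aldol the Z-boron enolate reacts through a Zimmerman–Traxler chair on the face away from the benzyl group of the (R)-auxiliary, setting C1 and C2 together as the syn pair that maps onto the cis lactone fusion, and adding the amine before the boron triflate keeps free Lewis acid away from the oxirane.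

Step 15
Reactants: 25 aldol adduct
Product: 26 β-hydroxy acid (C17′ carboxyl on C1, free 2-OH)
Conditions: LiOH, H2O2, THF/H2O, 0 °C; Na2SO3; cold 1 M HCl to pH 4
Reagents that add atoms: hydrogen peroxide (as lithium hydroperoxide), OO
Why: Hydroperoxide attacks the exocyclic imide carbonyl selectively and faster than the hindered secondary acetate, releasing the auxiliary without epimerising C1.

Step 16
Reactants: 26 β-hydroxy acid
Product: 28 tert-butyl δ-hydroxy-β-keto ester, via acyl imidazolide 27 (not isolated)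
Conditions: carbonyldiimidazole, THF, rt; then Mg(O2CCH2CO2t-Bu)2, rt; aq NH4Cl work-up
Reagents that add atoms: magnesium bis(mono-tert-butyl malonate), CC(C)(C)OC(=O)CC(=O)[O-].CC(C)(C)OC(=O)CC(=O)[O-].[Mg+2]
Why: Masamune–Brooks C-acylation of the magnesium malonate by the acyl imidazolide, followed by decarboxylation, adds C15 and C16 under near-neutral conditions compatible with the free hydroxyl, the acetate and the oxirane.

Step 17
Reactants: 28 β-keto ester
Product: 30 cis-5,6-disubstituted oxane-2,4-dione (C8 silyl ether), via acylketene 29 (not isolated)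
Conditions: PhMe (0.01 M), 100 °C
Reagents that add atoms: none
Why: tert-Butyl β-keto esters lose tert-butanol thermally to acylketenes, and capture by the C2 hydroxyl closes the six-membered lactone under neutral conditions without touching C1 or C2.

Step 18
Reactants: 30 silylated oxanedione
Product: 31 seco-diene oxanedione with free 8-OH
Conditions: HF·pyridine, pyridine, THF, 0 °C → rt
Reagents that add atoms: none
Why: Buffered fluoride desilylation removes the tertiary triethylsilyl ether without opening the oxirane and frees the allylic hydroxyl that eases the metathesis.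

Step 19
Reactants: 31 seco-diene
Product: 32 macrocyclic oxane-2,4-dione (14-membered ring, 6E)
Conditions: second-generation Grubbs catalyst RuCl2(=CHPh)(H2IMes)(PCy3) (10 mol%), 1,4-benzoquinone (cat), PhMe (1 mM), 80 °C
Reagents that add atoms: none
Why: Ring-closing metathesis joins the only two monosubstituted alkenes (C3=C4 is trisubstituted and inert); the cis-disubstituted six-membered ring holds the chains gauche, and the quaternary C8 next to the new alkene should enforce E geometry.

Step 20
Reactants: 32 macrocyclic oxanedione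
Product: 33 macrocyclic 3-diazo-oxane-2,4-dione
Conditions: 4-acetamidobenzenesulfonyl azide, Et3N (1.1 equiv), MeCN, 0 °C
Reagents that add atoms: 4-acetamidobenzenesulfonyl azide, CC(=O)Nc1ccc(cc1)S(=O)(=O)N=[N+]=[N-]
Why: Regitz diazo transfer to the acidic cyclic 1,3-dicarbonyl is fast at 0 °C with near-stoichiometric amine, conditions chosen to avoid β-elimination of the lactone oxygen or epimerisation at C1.

Step 21
Reactants: 33 diazo-oxanedione
Product: 36 target (1S,2S,3E,6E,8S,11S,12S,13R)-13-acetoxy-11,12-epoxy-8-hydroxycembra-3,6,15(17)-trien-16,2-olide, via ketene 34 (not isolated), via malonic half-acid 35 (not isolated)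
Conditions: hν (300 nm, Pyrex), MeCN/H2O 9:1, rt; then aq CH2O, Et2NH, rt → 45 °C
Reagents that add atoms: formaldehyde, C=O
Why: Excitation of the ring-locked 2-diazo-1,3-dicarbonyl expels N2 with a concerted 1,2-shift of C1 from C17′ to C15, so the C1–C15 bond forms as the oxanedione contracts to the γ-lactone carrying an exocyclic ketene (34); water gives the malonic half-acid 35, and amine/formaldehyde then add at C15 with loss of CO2 to leave the exocyclic methylene. The closest known reactions are the photochemical Wolff ring contraction of cyclic 2-diazo-1,3-diones (2-diazocyclohexane-1,3-diones to cyclopentanone acids, 3-diazochroman-2,4-diones and 3-diazopiperidine-2,4-diones to five-membered lactones and lactams) and the decarboxylative Mannich methylenation of α-carboxy-γ-butyrolactones. The five-membered lactone ring is closed by ring contraction of the six-membered ring, and no other ring is formed. C1 migrates with retention, so the cis C1/C2 relationship set by the syn aldol is carried over unchanged, while the new centre C15 in 35 is uncontrolled and is erased on methylenation. The step needs migration of C1 (ketone side) rather than ring oxygen (ester side) and rearrangement rather than carbene capture by the C3=C4 alkene or by O–H bonds. The syn-periplanar lock of the cyclic diazodione favours the concerted shift, alkyl outranks alkoxy in migratory aptitude, and the ring geometry keeps the diazo carbon out of cyclopropanation reach of the C2 vinyl group.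

**Compound list**

1 | (S)-(+)-linalool | C=C[C@@](C)(O)CCC=C(C)C | starting material
2 | (3S)-3,7-dimethyl-3-(triethylsilyloxy)octa-1,6-diene | C=C[C@@](C)(O[Si](CC)(CC)CC)CCC=C(C)C | intermediate
3 | ozonide (1,2,4-trioxolane) of 2 at the trisubstituted alkene | C=C[C@@](C)(O[Si](CC)(CC)CC)CCC1OOC(C)(C)O1 | intermediate (not isolated)
4 | (4S)-4-methyl-4-(triethylsilyloxy)hex-5-enal | C=C[C@@](C)(O[Si](CC)(CC)CC)CCC=O | intermediate
5 | methyl 2-[bis(2,2,2-trifluoroethoxy)phosphoryl]propanoate | COC(=O)C(C)P(=O)(OCC(F)(F)F)OCC(F)(F)F | starting material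
6 | methyl (2Z,6S)-2,6-dimethyl-6-(triethylsilyloxy)octa-2,7-dienoate | C=C[C@@](C)(O[Si](CC)(CC)CC)CC/C=C(/C)C(=O)OC | intermediate
7 | (2Z,6S)-2,6-dimethyl-6-(triethylsilyloxy)octa-2,7-dien-1-ol | C=C[C@@](C)(O[Si](CC)(CC)CC)CC/C=C(/C)CO | intermediate
8 | [(2R,3S)-2-methyl-3-[(3S)-3-methyl-3-(triethylsilyloxy)pent-4-enyl]oxiran-2-yl]methanol | C=C[C@@](C)(O[Si](CC)(CC)CC)CC[C@@H]1O[C@]1(C)CO | intermediate
9 | (2S,3S)-2-methyl-3-[(3S)-3-methyl-3-(triethylsilyloxy)pent-4-enyl]oxirane-2-carbaldehyde | C=C[C@@](C)(O[Si](CC)(CC)CC)CC[C@@H]1O[C@]1(C)C=O | intermediate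
10 | diisopinocampheylborinate of 11 | C=C[C@@](C)(O[Si](CC)(CC)CC)CC[C@@H]1O[C@]1(C)[C@H](OB([C@H]2C[C@H]3C[C@@H]([C@@H]2C)C3(C)C)[C@H]2C[C@H]3C[C@@H]([C@@H]2C)C3(C)C)CC=C | intermediate (not isolated)
11 | (1R)-1-[(2R,3S)-2-methyl-3-[(3S)-3-methyl-3-(triethylsilyloxy)pent-4-enyl]oxiran-2-yl]but-3-en-1-ol | C=C[C@@](C)(O[Si](CC)(CC)CC)CC[C@@H]1O[C@]1(C)[C@H](O)CC=C | intermediate
12 | acetate of 11 | C=C[C@@](C)(O[Si](CC)(CC)CC)CC[C@@H]1O[C@]1(C)[C@H](OC(C)=O)CC=C | intermediate
13 | B-alkyl-9-borabicyclo[3.3.1]nonane adduct of 12 | C=C[C@@](C)(O[Si](CC)(CC)CC)CC[C@@H]1O[C@]1(C)[C@H](OC(C)=O)CCCB1C2CCCC1CCC2 | intermediate (not isolated)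
14 | (1R)-4-hydroxy-1-[(2S,3S)-2-methyl-3-[(3S)-3-methyl-3-(triethylsilyloxy)pent-4-enyl]oxiran-2-yl]butyl acetate | C=C[C@@](C)(O[Si](CC)(CC)CC)CC[C@@H]1O[C@]1(C)[C@H](OC(C)=O)CCCO | intermediate
15 | corresponding 4-oxobutyl acetate (aldehyde) | C=C[C@@](C)(O[Si](CC)(CC)CC)CC[C@@H]1O[C@]1(C)[C@H](OC(C)=O)CCC=O | intermediate (not isolated)
16 | (4R)-4-acetoxy-4-[(2S,3S)-2-methyl-3-[(3S)-3-methyl-3-(triethylsilyloxy)pent-4-enyl]oxiran-2-yl]butanoic acid | C=C[C@@](C)(O[Si](CC)(CC)CC)CC[C@@H]1O[C@]1(C)[C@H](OC(C)=O)CCC(O)=O | intermediate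
17 | (R)-4-benzyl-1,3-oxazolidin-2-one | O=C1N[C@H](Cc2ccccc2)CO1 | starting material
18 | mixed pivalic anhydride of 16 | C=C[C@@](C)(O[Si](CC)(CC)CC)CC[C@@H]1O[C@]1(C)[C@H](OC(C)=O)CCC(=O)OC(=O)C(C)(C)C | intermediate (not isolated)
19 | N-acyl oxazolidinone of 16 with 17 | C=C[C@@](C)(O[Si](CC)(CC)CC)CC[C@@H]1O[C@]1(C)[C@H](OC(C)=O)CCC(=O)N2[C@H](Cc3ccccc3)COC2=O | intermediate
20 | pent-1-en-4-yne | C=CCC#C | starting material
21 | dimethyl[(1E)-2-methylpenta-1,4-dienyl]alane | C[Al](C)/C=C(\C)CC=C | intermediate (not isolated)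
22 | (2E)-3-methylhexa-2,5-dien-1-ol | OC/C=C(\C)CC=C | intermediate
23 | (2E)-3-methylhexa-2,5-dienal | O=C/C=C(\C)CC=C | intermediate
24 | (Z)-dibutylboron enolate of 19 | C=C[C@@](C)(O[Si](CC)(CC)CC)CC[C@@H]1O[C@]1(C)[C@H](OC(C)=O)C/C=C(\OB(CCCC)CCCC)N2[C@H](Cc3ccccc3)COC2=O | intermediate (not isolated)
25 | syn-aldol adduct (imide on C1, 2-OH; H-1 and H-2 syn as in the target) | C=C[C@@](C)(O[Si](CC)(CC)CC)CC[C@@H]1O[C@]1(C)[C@H](OC(C)=O)C[C@@H](C(=O)N2[C@H](Cc3ccccc3)COC2=O)[C@@H](O)/C=C(\C)CC=C | intermediate
26 | β-hydroxy acid from 25 | C=C[C@@](C)(O[Si](CC)(CC)CC)CC[C@@H]1O[C@]1(C)[C@H](OC(C)=O)C[C@@H](C(O)=O)[C@@H](O)/C=C(\C)CC=C | intermediate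
27 | acyl imidazolide of 26 | C=C[C@@](C)(O[Si](CC)(CC)CC)CC[C@@H]1O[C@]1(C)[C@H](OC(C)=O)C[C@@H](C(=O)n2ccnc2)[C@@H](O)/C=C(\C)CC=C | intermediate (not isolated)
28 | tert-butyl δ-hydroxy-β-keto ester | C=C[C@@](C)(O[Si](CC)(CC)CC)CC[C@@H]1O[C@]1(C)[C@H](OC(C)=O)C[C@@H](C(=O)CC(=O)OC(C)(C)C)[C@@H](O)/C=C(\C)CC=C | intermediate
29 | δ-hydroxy acylketene | C=C[C@@](C)(O[Si](CC)(CC)CC)CC[C@@H]1O[C@]1(C)[C@H](OC(C)=O)C[C@@H](C(=O)C=C=O)[C@@H](O)/C=C(\C)CC=C | intermediate (not isolated)
30 | (5R,6S)-cis-5,6-disubstituted oxane-2,4-dione, C8 triethylsilyl ether | C=C[C@@](C)(O[Si](CC)(CC)CC)CC[C@@H]1O[C@]1(C)[C@H](OC(C)=O)C[C@H]2C(=O)CC(=O)O[C@H]2/C=C(\C)CC=C | intermediate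
31 | desilylated oxanedione seco-diene (free 8-OH) | C=C[C@@](C)(O)CC[C@@H]1O[C@]1(C)[C@H](OC(C)=O)C[C@H]2C(=O)CC(=O)O[C@H]2/C=C(\C)CC=C | intermediate
32 | macrocyclic oxane-2,4-dione cis-fused at C1/C2 to the 14-membered ring (3E,6E; C8, C11, C12, C13 as in 36) | O=C1CC(=O)O[C@H]2/C=C(\C)C/C=C/[C@@](C)(O)CC[C@@H]3O[C@]3(C)[C@H](OC(C)=O)C[C@@H]12 | intermediate
33 | 3-diazo derivative of 32 | O=C1C(=[N+]=[N-])C(=O)O[C@H]2/C=C(\C)C/C=C/[C@@](C)(O)CC[C@@H]3O[C@]3(C)[C@H](OC(C)=O)C[C@@H]12 | intermediate
34 | ring-contracted α-(oxomethylidene) γ-lactone (ketene) | O=C=C1C(=O)O[C@H]2/C=C(\C)C/C=C/[C@@](C)(O)CC[C@@H]3O[C@]3(C)[C@H](OC(C)=O)C[C@@H]12 | intermediate (not isolated)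
35 | α-carboxy γ-lactone (malonic half-acid, C15 epimers) | OC(=O)C1C(=O)O[C@H]2/C=C(\C)C/C=C/[C@@](C)(O)CC[C@@H]3O[C@]3(C)[C@H](OC(C)=O)C[C@@H]12 | intermediate (not isolated)
36 | (1S,2S,3E,6E,8S,11S,12S,13R)-13-acetoxy-11,12-epoxy-8-hydroxycembra-3,6,15(17)-trien-16,2-olide | C=C1C(=O)O[C@H]2/C=C(\C)C/C=C/[C@@](C)(O)CC[C@@H]3O[C@]3(C)[C@H](OC(C)=O)C[C@@H]12 | target

**Step count and risks**

Total step count: 21.
Longest linear sequence: 19 steps (steps 1–11, then 14–21); the dienal branch is steps 12–13.

Three steps most likely to fail: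

1. The key contraction, step 21. The one-flask sequence may lose material through carbene O–H insertion in competition with the 1,2-shift, through opening of the trisubstituted oxirane by the free malonic half-acid, and through conjugate addition of the secondary amine to the newly formed enoate. The fallback for step 21 sets out from compound 33 and comes back to the route at compound 36; it makes the exocyclic methylene from C17′ itself instead of excising it. Compound 33 is irradiated in wet acetonitrile and the malonic half-acid 35 is isolated as its triethylammonium salt. Isobutyl chloroformate and N-methylmorpholine at −20 °C should convert it into the mixed isobutyl carbonic anhydride F1, and NaBH4 in the same flask should reduce this to the α-(hydroxymethyl) γ-lactone F2. Methanesulfonyl chloride and Et3N should then give the primary mesylate F3 in preference to reaction at the tertiary 8-OH, and DBU should effect β-elimination to 36.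

2. The macrocyclisation, step 19. Ring closure may be eroded by oligomerisation, slow turnover at the hindered vinyl carbinol, sequestration of the catalyst by the acidic enolised dione, double-bond migration in the skipped diene, or E/Z erosion. The fallback for step 19 sets out from compound 25 and comes back to the route at compound 32; it closes the 14-membered ring before the oxanedione exists. Compound 25 is desilylated with HF·pyridine to the dihydroxy imide F4, and metathesis on this flexible, non-acidic substrate should give the macrocyclic hydroxy imide F5. LiOH/H2O2 should then give the macrocyclic β-hydroxy acid F6, carbonyldiimidazole and Mg(O2CCH2CO2t-Bu)2 should give the macrocyclic tert-butyl β-keto ester F7, and heating in toluene should close the six-membered lactone to 32.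

3. The chemoselective hydroboration, step 9. Discrimination between the two monosubstituted alkenes may be incomplete, with over-hydroboration of the vinyl carbinol. The fallback for step 9 sets out from compound 9 and comes back to the route at compound 16; it replaces the allyl group by a propargyl group that is chemically distinct from the vinyl group. Propargylboration of 9 with allenylboronic acid pinacol ester under catalysis by the chiral phosphoric acid (R)-TRIP should give the homopropargylic alcohol F8, and acetylation should give the homopropargylic acetate F9. Dicyclohexylborane followed by buffered H2O2 should convert the alkyne into aldehyde 15, isolated here, and NaClO2/NaH2PO4/2-methylbut-2-ene should oxidise it to 16.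

**Further compounds**

F1 | step 21 | mixed isobutyl carbonic anhydride | CC(C)COC(=O)OC(=O)C1C(=O)O[C@H]2/C=C(\C)C/C=C/[C@@](C)(O)CC[C@@H]3O[C@]3(C)[C@H](OC(C)=O)C[C@@H]12
F2 | step 21 | α-(hydroxymethyl) γ-lactone | OCC1C(=O)O[C@H]2/C=C(\C)C/C=C/[C@@](C)(O)CC[C@@H]3O[C@]3(C)[C@H](OC(C)=O)C[C@@H]12
F3 | step 21 | primary mesylate | CS(=O)(=O)OCC1C(=O)O[C@H]2/C=C(\C)C/C=C/[C@@](C)(O)CC[C@@H]3O[C@]3(C)[C@H](OC(C)=O)C[C@@H]12
F4 | step 19 | dihydroxy imide | C=C[C@@](C)(O)CC[C@@H]1O[C@]1(C)[C@H](OC(C)=O)C[C@@H](C(=O)N2[C@H](Cc3ccccc3)COC2=O)[C@@H](O)/C=C(\C)CC=C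
F5 | step 19 | macrocyclic hydroxy imide | O[C@H]1/C=C(\C)C/C=C/[C@@](C)(O)CC[C@@H]2O[C@]2(C)[C@H](OC(C)=O)C[C@H]1C(=O)N3[C@H](Cc4ccccc4)COC3=O
F6 | step 19 | macrocyclic β-hydroxy acid | O[C@H]1/C=C(\C)C/C=C/[C@@](C)(O)CC[C@@H]2O[C@]2(C)[C@H](OC(C)=O)C[C@H]1C(O)=O
F7 | step 19 | macrocyclic tert-butyl β-keto ester | O[C@H]1/C=C(\C)C/C=C/[C@@](C)(O)CC[C@@H]2O[C@]2(C)[C@H](OC(C)=O)C[C@H]1C(=O)CC(=O)OC(C)(C)C
F8 | step 9 | homopropargylic alcohol | C=C[C@@](C)(O[Si](CC)(CC)CC)CC[C@@H]1O[C@]1(C)[C@H](O)CC#C
F9 | step 9 | homopropargylic acetate | C=C[C@@](C)(O[Si](CC)(CC)CC)CC[C@@H]1O[C@]1(C)[C@H](OC(C)=O)CC#C
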